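At early times the new flask is a racemate, so the excess of right-handed substrate is zero, and no reagent is dissolved yet.

| flask | left-handed substrate | right-handed substrate | gas | free catalyst | added ligand | remark | time |
|---|---|---|---|---|---|---|---|
| birch | 0.12 M | 0.12 M | 16 mM (held) | 0.12 mM | 0.18 mM | run made earlier |  |
| cedar | 0.12 M | 0.12 M | 16 mM (held) | 0.12 mM | 0.29 mM | run made earlier |  |
| larch | 0.12 M | 0.12 M | 16 mM (held) | 0.060 mM | 0.13 mM | run made earlier |  |
| flask | 0.12 M | 0.12 M | 16 mM (held) | 0.12 mM | 0.13 mM |  | 40 h |

- birch (time / h: right-handed substrate / %, left-handed substrate / %): 6.00: 49.5, 10.5; 15.0: 50.8, 0.8; 30.0: 48.9, 0.3; 50.0: 46.0, 1.8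
- cedar (time / h: right-handed substrate / %, left-handed substrate / %): 4.00: 48.7, 24.9; 8.00: 50.5, 11.7; 20.0: 48.7, 0; 50.0: 47.1, 0
- larch (time / h: right-handed substrate / %, left-handed substrate / %): 4.00: 50.4, 30.8; 8.00: 48.9, 20.2; 20.0: 49.2, 6.1; 50.0: 47.3, 0

(readings scatter by 1 percentage point)

- free catalyst is single-handed; left-handed substrate and right-handed substrate are mirror images of each other, charged as a racemate, each of them at the stated concentration
- at the start none of reagent is dissolved
- the analysis behind the earlier runs scatters by 1 percentage point, standard deviation
- steps that have been proposed: free catalyst + left-handed substrate <-> catalyst intermediate A; free catalyst + right-handed substrate <-> catalyst intermediate B; reagent + catalyst intermediate A -> free catalyst + left-handed product; reagent + catalyst intermediate B -> free catalyst + right-handed product; free catalyst + added ligand <-> idle complex; gas <-> reagent; reagent + free catalyst -> spent catalyst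

- whether the excess of right-handed substrate over left-handed substrate among what is left of the two reaches 80% by 40 h (no / yes)
- the highest excess of right-handed substrate over left-handed substrate among what is left of the two up to 40 h

Once the earlier runs get going, you see the left-handed substrate fall while the right-handed one barely moves. So follow one number, the separation, ln(c(right-handed substrate)/c(left-handed substrate)). It starts at zero and, for a pseudo-first-order fall, climbs in a straight line with time. An excess of 80% means a ratio of 9.00, so the needed separation is 2.20, the natural logarithm of that ratio.

In the middle of a run, you read the slope. Birch climbs at 0.258 h⁻¹, and its right-handed substrate loses only 0.00167 h⁻¹, a small correction that I drop. Cedar, with more added ligand and the same catalyst, climbs at 0.168 h⁻¹, slower. The new flask has less ligand than birch and the same catalyst, so my reckoning expects a steeper climb and a crossing before 8.50 h.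

Towards the end, catalyst loss is what could matter, but that time is short against the 40 h allowed. Cedar's left-handed reading is already 0% at 20.0 h, so I expect an excess close to complete.

The forecast says yes, with a top of 99.9%: “which reaches 80% excess in roughly 7 h”.

The new flask gives yes, with a top of >99.9%.

    free catalyst + left-handed substrate ⇌ catalyst intermediate A (K = 31.0 L mol⁻¹, k = 34000 L mol⁻¹ h⁻¹)
    free catalyst + right-handed substrate ⇌ catalyst intermediate B (K = 5.10 L mol⁻¹, k = 39000 L mol⁻¹ h⁻¹)
    reagent + catalyst intermediate A → free catalyst + left-handed product (k = 34000 L mol⁻¹ h⁻¹)
    reagent + catalyst intermediate B → free catalyst + right-handed product (k = 1100 L mol⁻¹ h⁻¹)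
    free catalyst + added ligand ⇌ idle complex (K = 27000 L mol⁻¹, k = 8900 L mol⁻¹ h⁻¹)
    gas ⇌ reagent, rate k6*(csat - [reagent]) (kL = 23.0 h⁻¹)
    reagent + free catalyst → spent catalyst (k = 3.20 L mol⁻¹ h⁻¹)

The new flask crosses at 7.35 h, sooner than 8.50 h, which makes its average slope 0.299 h⁻¹. Larch reads a separation of 2.09 at 20.0 h. A separation of 2.20 there would mean a left-handed reading of 5.47%, and the 6.1% read stands within the scatter of 1 percentage point of that, so this reading does not say on which side of 20.0 h larch crosses. In the new flask, spent catalyst is only 4.28% of the catalyst charged at 4.00 h, before the crossing. At 20.0 h it is 23.0%, and left-handed substrate is already down to 0.111%.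

(The readings stem from a simulated flask from invented constants; noise was put on by code.)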